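**Retrosynthetic overview**

1. Target 17 ⇐ acetylation of alcohol 16 ⇐ removal of the pentanediol auxiliary (oxidation, β-elimination) from cyclohexenyl ether 14.
2. 14 ⇐ 13 by disconnection of C1–C6: a bromide-terminated Prins (cation–olefin) cyclisation of a chiral acetal. It closes the only ring (the cyclohexene) and sets the C1–O and C5–Br stereocentres in one operation.
3. Enabling feature: in the cyclohexene ring the C1 oxygen and the C5 bromine are 1,3-cis across the C6 methylene (a γ-bromo alcohol, the retron of a halo-Prins reaction). C5 sits next to the quaternary C4, which can carry a vinyl group, and the cis C2=C3 bond holds C1 and the vinyl terminus together.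
4. 13 ⇐ Appel bromination of (R)-chlorohydrin 12 ⇐ Corey–Bakshi–Shibata reduction of chloromethyl enone 11 ⇐ vinylstannane 8 + Weinreb amide 9.
5. 8 ⇐ syn-hydrostannation of alkynyl dioxane 7 ⇐ ynal 5 + (2S,4S)-pentane-2,4-diol 6; 5 ⇐ methyl 2,2-dimethylbut-3-enoate 1 (homologation to enyne 3, formylation).

Key step: step 8

Remark on the chemistry: the pentanediol acetal is assumed to react by its usual course (cleavage of the C–O bond flanked by the axial methyl group, attack with inversion). Ring atoms are numbered as in the name of the target (C1 carries the acetate, C2=C3 is the alkene, C4 is quaternary, C5 carries bromine, C6 is the methylene); C1' and C2' are the side-chain carbons.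

**Route**

Step 1
Reactants: 1 methyl 2,2-dimethylbut-3-enoate
Product: 3 3,3-dimethylpent-1-en-4-yne, via 2,2-dimethylbut-3-enal 2 (not isolated)
Conditions: i-Bu2AlH (1.05 equiv), CH2Cl2, −78 °C; then MeOH, K2CO3, dimethyl (1-diazo-2-oxopropyl)phosphonate, −78 °C → rt; volatile product kept as a dried pentane solution
Reagents that add atoms: dimethyl (1-diazo-2-oxopropyl)phosphonate (Ohira–Bestmann reagent), COP(=O)(OC)C(=[N+]=[N-])C(C)=O
Why: Partial reduction of the α-quaternary ester stops at the aluminium hemiacetal, which releases aldehyde 2 on methanolysis, and Seyferth–Gilbert homologation with the Ohira–Bestmann reagent should convert this non-enolisable aldehyde into the terminal alkyne; no stereocentre is formed.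

Step 2
Reactants: 3 3,3-dimethylpent-1-en-4-yne
Product: 5 4,4-dimethylhex-5-en-2-ynal, via lithium acetylide 4 (not isolated)
Conditions: n-BuLi (1.05 equiv), THF, −78 °C; DMF (2 equiv), −78 → 0 °C; reverse quench into cold 10% aq. H3PO4
Reagents that add atoms: N,N-dimethylformamide, CN(C)C=O
Why: Formylation of a lithium acetylide with DMF is a standard ynal synthesis, and the acidic reverse quench prevents conjugate addition of the liberated dimethylamine; no stereocentre is formed.

Step 3
Reactants: 5 4,4-dimethylhex-5-en-2-ynal; 6 (2S,4S)-pentane-2,4-diol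
Product: 7 (4S,6S)-2-(3,3-dimethylpent-4-en-1-yn-1-yl)-4,6-dimethyl-1,3-dioxane
Conditions: pyridinium p-toluenesulfonate (5 mol%), MgSO4, CH2Cl2, rt
Reagents that add atoms: none
Why: Acid-catalysed acetalisation; the diol is C2-symmetric, so the acetal carbon is not a stereocentre and a single dioxane should form, which serves as protecting group, chiral auxiliary and latent oxocarbenium ion.

Step 4
Reactants: 7 (4S,6S)-2-(3,3-dimethylpent-4-en-1-yn-1-yl)-4,6-dimethyl-1,3-dioxane
Product: 8 tributyl[(1E)-1-[(4S,6S)-4,6-dimethyl-1,3-dioxan-2-yl]-3,3-dimethylpenta-1,4-dien-1-yl]stannane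
Conditions: Bu3SnH (1.1 equiv), PdCl2(PPh3)2 (2 mol%), THF, 0 °C → rt
Reagents that add atoms: tributyltin hydride, CCCC[SnH](CCCC)CCCC
Why: Palladium-catalysed hydrostannation is a syn addition that should place tin on the alkyne carbon remote from the quaternary centre and next to the acetal, so the acetal carbon (future C1) is locked cis to C4 across the future C2=C3 bond, the geometry the ring closure needs; the isolated vinyl group does not react under these non-radical conditions.

Step 5
Reactants: 8 tributyl[(1E)-1-[(4S,6S)-4,6-dimethyl-1,3-dioxan-2-yl]-3,3-dimethylpenta-1,4-dien-1-yl]stannane; 9 2-chloro-N-methoxy-N-methylacetamide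
Product: 11 (3E)-1-chloro-3-[(4S,6S)-4,6-dimethyl-1,3-dioxan-2-yl]-5,5-dimethylhepta-3,6-dien-2-one, via vinyllithium 10 (not isolated)
Conditions: n-BuLi (1.05 equiv), THF, −78 °C; then 9 (1.2 equiv), −78 → −40 °C; AcOH (1.2 equiv) in THF, −78 °C
Reagents that add atoms: none
Why: Tin–lithium exchange proceeds with retention of alkene geometry, and the vinyllithium should add once to the Weinreb amide, whose chelated tetrahedral adduct collapses to the chloromethyl ketone only on the acidic quench.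

Step 6
Reactants: 11 (3E)-1-chloro-3-[(4S,6S)-4,6-dimethyl-1,3-dioxan-2-yl]-5,5-dimethylhepta-3,6-dien-2-one
Product: 12 (2R,3Z)-1-chloro-3-[(4S,6S)-4,6-dimethyl-1,3-dioxan-2-yl]-5,5-dimethylhepta-3,6-dien-2-ol
Conditions: (R)-2-methyl-CBS-oxazaborolidine [(R)-tetrahydro-1-methyl-3,3-diphenyl-1H,3H-pyrrolo[1,2-c][1,3,2]oxazaborole] (20 mol%), catecholborane (1.5 equiv), toluene, −78 °C; MeOH quench, neutral work-up
Reagents that add atoms: none
Why: Corey–Bakshi–Shibata reduction in which the bulky trisubstituted alkenyl group acts as the large and CH2Cl as the small substituent, so the (R)-oxazaborolidine should give the (R)-chlorohydrin at C1' (reagent control), while catecholborane at −78 °C should spare the vinyl group.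

Step 7
Reactants: 12 (2R,3Z)-1-chloro-3-[(4S,6S)-4,6-dimethyl-1,3-dioxan-2-yl]-5,5-dimethylhepta-3,6-dien-2-ol
Product: 13 (4S,6S)-2-[(2S,3E)-2-bromo-1-chloro-5,5-dimethylhepta-3,6-dien-3-yl]-4,6-dimethyl-1,3-dioxane
Conditions: CBr4 (1.3 equiv), PPh3 (1.4 equiv), CH2Cl2, 0 °C
Reagents that add atoms: carbon tetrabromide, BrC(Br)(Br)Br
Why: Appel reaction in which bromide displaces the alkoxyphosphonium group by SN2 with inversion, turning the (R)-alcohol into the (S)-bromide at C1'; the SN2' path is blocked because its terminus (future C3) is neopentyl, and ionisation is disfavoured by the β-chlorine and the acetal-bearing alkene.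

Step 8
Reactants: 13 (4S,6S)-2-[(2S,3E)-2-bromo-1-chloro-5,5-dimethylhepta-3,6-dien-3-yl]-4,6-dimethyl-1,3-dioxane
Product: 14 (2S,4S)-4-{[(1R,5S)-5-bromo-2-[(1S)-1-bromo-2-chloroethyl]-4,4-dimethylcyclohex-2-en-1-yl]oxy}pentan-2-ol
Conditions: TiBr4 (2.0 equiv), 2,6-di-tert-butyl-4-methylpyridine (1.5 equiv), CH2Cl2 (0.02 M), −78 → −45 °C; then sat. aq. NaHCO3
Reagents that add atoms: titanium tetrabromide, Br[Ti](Br)(Br)Br
Why: TiBr4 binds the acetal oxygen that is flanked by the axial methyl group of the (4S,6S)-dioxane, the C1–O bond opens to a tight oxocarbenium–titanate ion pair, the terminal carbon of the vinyl group (the future C6) attacks C1 anti to the departing oxygen, and the positive charge that develops at C5 is quenched by bromide from the titanate. The closest known reaction type is the Lewis-acid-mediated cation–olefin (Prins) cyclisation of chiral pentanediol acetals with halide termination, which gives 3-halocycloalkyl ethers. The cyclohexene ring closes in the 6-endo-trig mode with respect to the vinyl group (exo with respect to the C=O+ unit); the 5-exo alternative would need a primary cation and is not expected. C1 is controlled by the auxiliary (invertive opening of the (4S,6S)-acetal gives 1R, the alkenyl carbon ranking above the new CH2), and C5 is controlled relative to C1 by collapse of the ion pair on the ring face that carries the C1 oxygen, to which the titanate stays tethered through the opened auxiliary, giving the 1,3-cis (5S) bromo ether in which both groups can be equatorial. The step needs Markovnikov regioselectivity (secured by the monosubstituted alkene), facial selectivity at C1 (secured by the acetal) and bromide capture that outruns a 1,2-methyl shift from C4 to C5. The last is favoured by the low temperature, the high bromide activity of TiBr4 and the electron-poor C2=C3 bond with its bromochloroethyl substituent, which makes the rearranged tertiary allylic cation unattractive; the cis C2=C3 bond and the gem-dimethyl group hold C1 and the vinyl terminus within bonding distance, and the C1' bromide is not ionised because its allyl cation would carry the oxocarbenium centre.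

Step 9
Reactants: 14 (2S,4S)-4-{[(1R,5S)-5-bromo-2-[(1S)-1-bromo-2-chloroethyl]-4,4-dimethylcyclohex-2-en-1-yl]oxy}pentan-2-ol
Product: 15 (4S)-4-{[(1R,5S)-5-bromo-2-[(1S)-1-bromo-2-chloroethyl]-4,4-dimethylcyclohex-2-en-1-yl]oxy}pentan-2-one
Conditions: Dess–Martin periodinane (1,1,1-triacetoxy-1,1-dihydro-1,2-benziodoxol-3(1H)-one, 1.3 equiv), NaHCO3, CH2Cl2, 0 °C → rt
Reagents that add atoms: none
Why: Dess–Martin oxidation of the secondary hydroxyl of the opened auxiliary under buffered, non-basic conditions should give the β-alkoxy ketone needed for its removal without touching the halides or the ring stereocentres.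

Step 10
Reactants: 15 (4S)-4-{[(1R,5S)-5-bromo-2-[(1S)-1-bromo-2-chloroethyl]-4,4-dimethylcyclohex-2-en-1-yl]oxy}pentan-2-one
Product: 16 (1R,5S)-5-bromo-2-[(1S)-1-bromo-2-chloroethyl]-4,4-dimethylcyclohex-2-en-1-ol
Conditions: dibenzylammonium trifluoroacetate (30 mol%), toluene, 50 °C
Reagents that add atoms: none
Why: Amine-salt-catalysed retro-oxa-Michael reaction (E1cB-type β-elimination through the enamine/iminium of the methyl ketone) should expel the C1 alkoxide as the free allylic alcohol and pent-3-en-2-one without breaking the C1–O bond, so C1 keeps its configuration; the nearly neutral conditions are chosen to spare the allylic bromide.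

Step 11
Reactants: 16 (1R,5S)-5-bromo-2-[(1S)-1-bromo-2-chloroethyl]-4,4-dimethylcyclohex-2-en-1-ol
Product: 17 (1R,5S)-5-bromo-2-[(1S)-1-bromo-2-chloroethyl]-4,4-dimethylcyclohex-2-en-1-yl acetate
Conditions: Ac2O (1.5 equiv), pyridine, 4-(dimethylamino)pyridine (5 mol%), CH2Cl2, 0 °C
Reagents that add atoms: acetic anhydride, CC(=O)OC(C)=O
Why: Nucleophile-catalysed acetylation of the secondary allylic alcohol proceeds at oxygen with retention at C1 and should give the target.

**Compound list**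

1 | methyl 2,2-dimethylbut-3-enoate | COC(=O)C(C)(C)C=C | starting material
2 | 2,2-dimethylbut-3-enal | O=CC(C)(C)C=C | intermediate
3 | 3,3-dimethylpent-1-en-4-yne | C#CC(C)(C)C=C | intermediate
4 | (3,3-dimethylpent-4-en-1-yn-1-yl)lithium | [Li]C#CC(C)(C)C=C | intermediate
5 | 4,4-dimethylhex-5-en-2-ynal | O=CC#CC(C)(C)C=C | intermediate
6 | (2S,4S)-pentane-2,4-diol | C[C@H](O)C[C@H](C)O | starting material
7 | (4S,6S)-2-(3,3-dimethylpent-4-en-1-yn-1-yl)-4,6-dimethyl-1,3-dioxane | C=CC(C)(C)C#CC1O[C@@H](C)C[C@H](C)O1 | intermediate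
8 | tributyl[(1E)-1-[(4S,6S)-4,6-dimethyl-1,3-dioxan-2-yl]-3,3-dimethylpenta-1,4-dien-1-yl]stannane | C=CC(C)(C)/C=C(\C1O[C@@H](C)C[C@H](C)O1)[Sn](CCCC)(CCCC)CCCC | intermediate
9 | 2-chloro-N-methoxy-N-methylacetamide | CON(C)C(=O)CCl | starting material
10 | [(1Z)-1-[(4S,6S)-4,6-dimethyl-1,3-dioxan-2-yl]-3,3-dimethylpenta-1,4-dien-1-yl]lithium | C=CC(C)(C)/C=C(\C1O[C@@H](C)C[C@H](C)O1)[Li] | intermediate
11 | (3E)-1-chloro-3-[(4S,6S)-4,6-dimethyl-1,3-dioxan-2-yl]-5,5-dimethylhepta-3,6-dien-2-one | C=CC(C)(C)/C=C(\C1O[C@@H](C)C[C@H](C)O1)C(=O)CCl | intermediate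
12 | (2R,3Z)-1-chloro-3-[(4S,6S)-4,6-dimethyl-1,3-dioxan-2-yl]-5,5-dimethylhepta-3,6-dien-2-ol | C=CC(C)(C)/C=C(\C1O[C@@H](C)C[C@H](C)O1)[C@@H](O)CCl | intermediate
13 | (4S,6S)-2-[(2S,3E)-2-bromo-1-chloro-5,5-dimethylhepta-3,6-dien-3-yl]-4,6-dimethyl-1,3-dioxane | C=CC(C)(C)/C=C(\C1O[C@@H](C)C[C@H](C)O1)[C@H](Br)CCl | intermediate
14 | (2S,4S)-4-{[(1R,5S)-5-bromo-2-[(1S)-1-bromo-2-chloroethyl]-4,4-dimethylcyclohex-2-en-1-yl]oxy}pentan-2-ol | C[C@H](O)C[C@H](C)O[C@@H]1C[C@H](Br)C(C)(C)C=C1[C@H](Br)CCl | intermediate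
15 | (4S)-4-{[(1R,5S)-5-bromo-2-[(1S)-1-bromo-2-chloroethyl]-4,4-dimethylcyclohex-2-en-1-yl]oxy}pentan-2-one | CC(=O)C[C@H](C)O[C@@H]1C[C@H](Br)C(C)(C)C=C1[C@H](Br)CCl | intermediate
16 | (1R,5S)-5-bromo-2-[(1S)-1-bromo-2-chloroethyl]-4,4-dimethylcyclohex-2-en-1-ol | O[C@@H]1C[C@H](Br)C(C)(C)C=C1[C@H](Br)CCl | intermediate
17 | (1R,5S)-5-bromo-2-[(1S)-1-bromo-2-chloroethyl]-4,4-dimethylcyclohex-2-en-1-yl acetate | CC(=O)O[C@@H]1C[C@H](Br)C(C)(C)C=C1[C@H](Br)CCl | target

**Step count and risks**

Total step count: 11. Longest linear sequence: 11 steps (1 → 17); 6 and 9 are purchased.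

Steps most likely to fail:

1. Step 8 (key cyclisation). Before bromide is delivered, the secondary cation developing at C5 may undergo a 1,2-methyl shift from C4, or the hindered vinyl group may react so slowly that the acetal re-closes or loses facial control through a free oxocarbenium ion. The fallback forms the same C1–C6 bond without a carbocation at C5. It sets out from 13: buffered Wacker–Tsuji oxidation (PdCl2, CuCl, O2, DMF–H2O) of the vinyl group should give (4E,6S)-6-bromo-7-chloro-5-[(4S,6S)-4,6-dimethyl-1,3-dioxan-2-yl]-3,3-dimethylhept-4-en-2-one F1. Its only enolisable position is the methyl group, so Me3SiOTf/Et3N should give {[(4E,6S)-6-bromo-7-chloro-5-[(4S,6S)-4,6-dimethyl-1,3-dioxan-2-yl]-3,3-dimethylhepta-1,4-dien-2-yl]oxy}trimethylsilane F2. A TiCl4-mediated intramolecular Mukaiyama-type addition of the silyl enol ether to the chiral acetal (−78 °C, same sense of induction) should give (5R)-4-[(1S)-1-bromo-2-chloroethyl]-5-{[(2S,4S)-4-hydroxypentan-2-yl]oxy}-2,2-dimethylcyclohex-3-en-1-one F3. Dess–Martin oxidation should give (5R)-4-[(1S)-1-bromo-2-chloroethyl]-2,2-dimethyl-5-{[(2S)-4-oxopentan-2-yl]oxy}cyclohex-3-en-1-one F4, and dibenzylammonium trifluoroacetate, which should engage the unhindered methyl ketone and not the ring ketone flanked by the quaternary carbon, should release (5R)-4-[(1S)-1-bromo-2-chloroethyl]-5-hydroxy-2,2-dimethylcyclohex-3-en-1-one F5. Evans–Saksena reduction (Me4NBH(OAc)3, MeCN–AcOH, −20 °C) should deliver hydride from the C1 oxygen and give the trans diol (1R,3R)-4-[(1S)-1-bromo-2-chloroethyl]-6,6-dimethylcyclohex-4-ene-1,3-diol F6. Acetylation of the less hindered allylic hydroxyl (Ac2O, pyridine, 0 °C) should give (1R,5R)-2-[(1S)-1-bromo-2-chloroethyl]-5-hydroxy-4,4-dimethylcyclohex-2-en-1-yl acetate F7, and invertive bromination of the neopentyl alcohol (CBr4, P(n-C8H17)3, toluene, 70 °C) comes back to the route at 17. This last bromination is itself difficult.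

2. Step 10 (auxiliary removal). Under the amine-salt conditions the secondary allylic bromide at C1' may be displaced or epimerised, or the retro-oxa-Michael reaction may stall because the alkoxide re-adds to pentenone. The fallback carries the C1' oxygen as a silyl ether through cyclisation and auxiliary removal and introduces the bromide last. It sets out from 12: t-BuMe2SiOTf/2,6-lutidine should give tert-butyl{[(2R,3Z)-1-chloro-3-[(4S,6S)-4,6-dimethyl-1,3-dioxan-2-yl]-5,5-dimethylhepta-3,6-dien-2-yl]oxy}dimethylsilane F8. The same TiBr4 cyclisation (silyl ether expected to survive at −78 °C) should give (2S,4S)-4-{[(1R,5S)-5-bromo-2-[(1R)-1-{[tert-butyl(dimethyl)silyl]oxy}-2-chloroethyl]-4,4-dimethylcyclohex-2-en-1-yl]oxy}pentan-2-ol F9. Dess–Martin oxidation should give (4S)-4-{[(1R,5S)-5-bromo-2-[(1R)-1-{[tert-butyl(dimethyl)silyl]oxy}-2-chloroethyl]-4,4-dimethylcyclohex-2-en-1-yl]oxy}pentan-2-one F10, and K2CO3 in MeOH, now tolerated, should give (1R,5S)-5-bromo-2-[(1R)-1-{[tert-butyl(dimethyl)silyl]oxy}-2-chloroethyl]-4,4-dimethylcyclohex-2-en-1-ol F11. Acetylation should give (1R,5S)-5-bromo-2-[(1R)-1-{[tert-butyl(dimethyl)silyl]oxy}-2-chloroethyl]-4,4-dimethylcyclohex-2-en-1-yl acetate F12, HF·pyridine should give (1R,5S)-5-bromo-2-[(1R)-2-chloro-1-hydroxyethyl]-4,4-dimethylcyclohex-2-en-1-yl acetate F13, and Appel bromination (CBr4, PPh3) with inversion at C1' comes back to the route at 17.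

3. Step 5 (acylation). The vinyllithium may deprotonate the acidic α-chloro amide or displace its chloride instead of adding to the carbonyl group. The fallback avoids the organolithium and introduces chlorine afterwards. It sets out from 8: Stille-type acylation with acetyl chloride (Pd2(dba)3, P(2-furyl)3, THF, 50 °C) should give, with retention of geometry, (3E)-3-[(4S,6S)-4,6-dimethyl-1,3-dioxan-2-yl]-5,5-dimethylhepta-3,6-dien-2-one F14. LiN(SiMe3)2/Me3SiCl (THF, −78 °C) should enolise the only acidic position, the methyl group, to {[(3Z)-3-[(4S,6S)-4,6-dimethyl-1,3-dioxan-2-yl]-5,5-dimethylhepta-1,3,6-trien-2-yl]oxy}trimethylsilane F15, and N-chlorosuccinimide (THF, 0 °C) comes back to the route at 11.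

Further compounds
F1 | step 8 | (4E,6S)-6-bromo-7-chloro-5-[(4S,6S)-4,6-dimethyl-1,3-dioxan-2-yl]-3,3-dimethylhept-4-en-2-one | CC(=O)C(C)(C)/C=C(\C1O[C@@H](C)C[C@H](C)O1)[C@H](Br)CCl
F2 | step 8 | {[(4E,6S)-6-bromo-7-chloro-5-[(4S,6S)-4,6-dimethyl-1,3-dioxan-2-yl]-3,3-dimethylhepta-1,4-dien-2-yl]oxy}trimethylsilane | C=C(O[Si](C)(C)C)C(C)(C)/C=C(\C1O[C@@H](C)C[C@H](C)O1)[C@H](Br)CCl
F3 | step 8 | (5R)-4-[(1S)-1-bromo-2-chloroethyl]-5-{[(2S,4S)-4-hydroxypentan-2-yl]oxy}-2,2-dimethylcyclohex-3-en-1-one | C[C@H](O)C[C@H](C)O[C@@H]1CC(=O)C(C)(C)C=C1[C@H](Br)CCl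
F4 | step 8 | (5R)-4-[(1S)-1-bromo-2-chloroethyl]-2,2-dimethyl-5-{[(2S)-4-oxopentan-2-yl]oxy}cyclohex-3-en-1-one | CC(=O)C[C@H](C)O[C@@H]1CC(=O)C(C)(C)C=C1[C@H](Br)CCl
F5 | step 8 | (5R)-4-[(1S)-1-bromo-2-chloroethyl]-5-hydroxy-2,2-dimethylcyclohex-3-en-1-one | O[C@@H]1CC(=O)C(C)(C)C=C1[C@H](Br)CCl
F6 | step 8 | (1R,3R)-4-[(1S)-1-bromo-2-chloroethyl]-6,6-dimethylcyclohex-4-ene-1,3-diol | O[C@@H]1C[C@@H](O)C(C)(C)C=C1[C@H](Br)CCl
F7 | step 8 | (1R,5R)-2-[(1S)-1-bromo-2-chloroethyl]-5-hydroxy-4,4-dimethylcyclohex-2-en-1-yl acetate | CC(=O)O[C@@H]1C[C@@H](O)C(C)(C)C=C1[C@H](Br)CCl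
F8 | step 10 | tert-butyl{[(2R,3Z)-1-chloro-3-[(4S,6S)-4,6-dimethyl-1,3-dioxan-2-yl]-5,5-dimethylhepta-3,6-dien-2-yl]oxy}dimethylsilane | C=CC(C)(C)/C=C(\C1O[C@@H](C)C[C@H](C)O1)[C@@H](O[Si](C)(C)C(C)(C)C)CCl
F9 | step 10 | (2S,4S)-4-{[(1R,5S)-5-bromo-2-[(1R)-1-{[tert-butyl(dimethyl)silyl]oxy}-2-chloroethyl]-4,4-dimethylcyclohex-2-en-1-yl]oxy}pentan-2-ol | C[C@H](O)C[C@H](C)O[C@@H]1C[C@H](Br)C(C)(C)C=C1[C@@H](O[Si](C)(C)C(C)(C)C)CCl
F10 | step 10 | (4S)-4-{[(1R,5S)-5-bromo-2-[(1R)-1-{[tert-butyl(dimethyl)silyl]oxy}-2-chloroethyl]-4,4-dimethylcyclohex-2-en-1-yl]oxy}pentan-2-one | CC(=O)C[C@H](C)O[C@@H]1C[C@H](Br)C(C)(C)C=C1[C@@H](O[Si](C)(C)C(C)(C)C)CCl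
F11 | step 10 | (1R,5S)-5-bromo-2-[(1R)-1-{[tert-butyl(dimethyl)silyl]oxy}-2-chloroethyl]-4,4-dimethylcyclohex-2-en-1-ol | O[C@@H]1C[C@H](Br)C(C)(C)C=C1[C@@H](O[Si](C)(C)C(C)(C)C)CCl
F12 | step 10 | (1R,5S)-5-bromo-2-[(1R)-1-{[tert-butyl(dimethyl)silyl]oxy}-2-chloroethyl]-4,4-dimethylcyclohex-2-en-1-yl acetate | CC(=O)O[C@@H]1C[C@H](Br)C(C)(C)C=C1[C@@H](O[Si](C)(C)C(C)(C)C)CCl
F13 | step 10 | (1R,5S)-5-bromo-2-[(1R)-2-chloro-1-hydroxyethyl]-4,4-dimethylcyclohex-2-en-1-yl acetate | CC(=O)O[C@@H]1C[C@H](Br)C(C)(C)C=C1[C@@H](O)CCl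
F14 | step 5 | (3E)-3-[(4S,6S)-4,6-dimethyl-1,3-dioxan-2-yl]-5,5-dimethylhepta-3,6-dien-2-one | C=CC(C)(C)/C=C(\C1O[C@@H](C)C[C@H](C)O1)C(C)=O
F15 | step 5 | {[(3Z)-3-[(4S,6S)-4,6-dimethyl-1,3-dioxan-2-yl]-5,5-dimethylhepta-1,3,6-trien-2-yl]oxy}trimethylsilane | C=CC(C)(C)/C=C(\C1O[C@@H](C)C[C@H](C)O1)C(=C)O[Si](C)(C)C
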